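(The runs are calculated on assumed constants, and the scatter is random.)

Read the earlier runs as a ladder of times, fastest rung first, then count the protic impurity in powers of ten, so that one quantity comes out: what a unit of impurity costs in target.

common to all: substrate 0.079 M (fed, over 40 min); coupling partner 0.0948 M

| charge | protic impurity | remark | time |
|---|---|---|---|
| north-west | 0.042 mM | run made earlier; the fed solution adds 0.25 times the starting volume |  |
| north-east | 0.47 mM | run made earlier; the fed solution adds 0.25 times the starting volume |  |
| south | 3.6 mM | run made earlier; the fed solution adds 0.25 times the starting volume |  |
| dawn | 0.0500 mM | the fed solution adds 0.25 times the starting volume | 6.0 h |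
| noon | 0.150 mM | the fed solution adds 0.25 times the starting volume | 6.0 h |
| dusk | 0.400 mM | the fed solution adds 0.25 times the starting volume | 6.0 h |
| autumn | 1.20 mM | the fed solution adds 0.25 times the starting volume | 6.0 h |
| winter | 4.00 mM | the fed solution adds 0.25 times the starting volume | 6.0 h |

- north-west (time / h: target / %, substrate / %): 0.500: 38.0, 24.0; 1.50: 60.9, 24.0; 3.00: 62.0, 22.8; 4.00: 63.1, 22.4; 6.00: 62.9, 23.1
- north-east (time / h: target / %, substrate / %): 0.500: 36.7, 24.9; 0.833: 54.4, 30.3; 1.50: 61.6, 24.0; 3.00: 61.5, 22.6; 6.00: 61.8, 23.1
- south (time / h: target / %, substrate / %): 0.500: 37.9, 25.8; 1.50: 60.1, 27.5; 3.00: 60.0, 25.6; 4.00: 60.4, 25.7; 6.00: 60.0, 24.8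

(scatter of a reading: 0.5 percentage points)

- charges are per starting volume, the dose included; the dosed solution carries all of it
- percentages count the whole charge, also what has not yet gone in
- "hardly changes" means that all values lie within two and a half points (for a concentration: within two and a half percent of the largest)

* amount of target at the end, in percent of the substrate charged for dawn, noon, dusk, autumn, winter, in this order
* how the row runs (rises all the way / falls all the way / rises, then falls / hardly changes / falls, then rises)

On the first rung, inside the feed, the north-west run at 0.500 h has received 75.0% of its substrate and shows 38.0% target and 24.0% substrate, so 13 percentage points of what has gone in is already neither. On the second rung, after the feed ends at 40 min, the target of that run climbs to 60.9% by 1.50 h. On the last rung, from 3.00 h up to the asked time of 6.0 h, an end time about ten times the length of the feed, the target readings of that run stay between 62.0% and 63.1%, with a scatter of 0.5 points, and substrate reads 23.1% at the last reading. A halt with substrate still present, in a flask charged with 1.20 of coupling partner per substrate, suggests that the coupling partner is the limiting reagent, so the asked time can be read as a plateau.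

The last three target readings average 62.7% in the north-west run and 60.1% in the south run. Turned into concentrations, they give x = 0.562, the exchange ratio, meaning moles of target lost per mole of protic impurity charged. Taken as a straight loss in concentration, a step of impurity from dusk to winter, ten times the charge, costs ten times as much as the decade below it, so this reckoning has noon just 0.071 points under dawn, dusk at 62.4% and winter at 59.8%. Its drop from dawn to winter is 2.8 points against a margin of 2.5 points, with readings scattering by 0.5 points, so it commits narrowly to a fall.

The forecast gives 62.7%, 62.2%, 61.7%, 61% and 60%, with the shape falls all the way, and says “the row falls gently all the way”. This reckoning shares that shape, but at dusk the forecast stands at 61.7%, lower than this reckoning.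

The flask gives 62.4%, 62.4%, 62.3%, 61.9% and 60.7%, a drop of 1.7 points, so the row hardly changes.

    substrate + 2 coupling partner → side product (k = 0.240 /M²/s)
    coupling partner → decomposed reagent (k = 1.70 × 10⁻⁴ /s)
    substrate + coupling partner → target (k = 0.0370 /M/s)
    coupling partner + protic impurity → quenched reagent (k = 0.0200 /M/s)

At 6.00 h the winter flask holds 25.6% substrate against 23.2% in the dawn flask, with coupling partner at 0% and quenched reagent at 0.00288 M. Applied to the autumn flask, x gives a drop from dawn of 0.82 points, and autumn stands 0.5 points below dawn.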